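Everything rests on taking pyrrole ring A apart at C-3–C-3a, N-1–C-7a and N-1–C-2 (indole-type locants; ring B is C-3a to C-7a, azepine ring C runs through N-1, C-7a and C-7). Because C-3a and C-7a belong to rings A and B, C-7a also to ring C, and C-2 carries the pendant lactone, these atoms map onto a cyclohexane-1,3-dione bearing an azidobutyl chain beside one carbonyl and onto a lactone bromomethyl ketone. In one operation the dione is C-alkylated, the azide reduced and the amine condensed with the neighbouring ring carbonyl and the side-chain ketone, closing rings C and A and leaving C-4 as the ketone on which lactone ring D is built.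

Key step: step 9

Remarks on the chemistry:
- Locants: from 21 onwards the pyrrole/cyclohexane bicycle is numbered as an indole, with a butane-1,4-diyl bridge from N-1 to C-7 (ring C). Lactone ring D is fused at C-4/C-5 with its ring oxygen on C-5 and its methyl-bearing α-carbon on C-4.
- Assumption: the (1R,2R) catalyst of step 1 is taken to give the (S) adduct; if correlation shows the opposite sense, the (1S,2S) antipode is used with no other change.
- The malonate-derived carbon in 3, 5, 6, 7 and 8 is an unassigned mixture of configurations. This has no consequence, because it becomes the equilibrated C-4 of 9.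
- Any minor enantiomer from step 1 becomes a diastereomer at step 9 and is to be removed there by chromatography.

Step 1
Reactants: 1 tert-butyl ethyl malonate; 2 (E)-hex-3-en-2-one
Product: 3 1-tert-butyl 3-ethyl 2-[(3S)-5-oxohexan-3-yl]propanedioate
Conditions: 1-[(1R,2R)-2-amino-1,2-diphenylethyl]-3-[3,5-bis(trifluoromethyl)phenyl]thiourea (10 mol %), PhCO2H (10 mol %), toluene, rt
Reagents that add atoms: none
Why: Iminium activation of the enone by the primary amine while the thiourea binds the malonate gives an enantioselective organocatalytic Michael addition, the catalyst shielding one face of the enone so that the ethyl-bearing carbon is set as S (the malonate carbon being an irrelevant epimer mixture).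

Step 2
Reactants: 3 1-tert-butyl 3-ethyl 2-[(3S)-5-oxohexan-3-yl]propanedioate; 4 1-chloro-4-iodobutane
Product: 5 1-tert-butyl 3-ethyl 2-(4-chlorobutyl)-2-[(3S)-5-oxohexan-3-yl]propanedioate
Conditions: NaH (1.0 equiv), DMF, 0 °C; 4 (1.2 equiv), rt
Reagents that add atoms: none
Why: Malonic ester alkylation: the malonate C–H is far more acidic than the ketone α-hydrogens, so one equivalent of NaH forms only the malonate anion, which displaces iodide in an SN2 reaction while the poorer chloride leaving group is kept for the next step.

Step 3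
Reactants: 5 1-tert-butyl 3-ethyl 2-(4-chlorobutyl)-2-[(3S)-5-oxohexan-3-yl]propanedioate
Product: 6 1-tert-butyl 3-ethyl 2-(4-azidobutyl)-2-[(3S)-5-oxohexan-3-yl]propanedioate
Conditions: NaN3 (1.5 equiv), NaI (10 mol %), DMF, 60 °C
Reagents that add atoms: sodium azide, [Na+].[N-]=[N+]=[N-]
Why: SN2 displacement of the primary chloride by azide (iodide-assisted, Finkelstein-type) is carried out here on a neutral, non-enolised substrate, so the azide never meets a hot dione enolate and no HN3 is liberated.

Step 4
Reactants: 6 1-tert-butyl 3-ethyl 2-(4-azidobutyl)-2-[(3S)-5-oxohexan-3-yl]propanedioate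
Product: 7 tert-butyl (6S)-1-(4-azidobutyl)-6-ethyl-2,4-dioxocyclohexane-1-carboxylate
Conditions: LiN(SiMe3)2 (2.2 equiv), THF, −78 → 0 °C; then 1 M HCl
Reagents that add atoms: none
Why: Kinetic deprotonation of the methyl ketone at its unhindered CH3 followed by an intramolecular Claisen (Dieckmann-type) condensation onto the ethyl ester closes the cyclohexane-1,3-dione, the tert-butyl ester being too hindered to be attacked and the low temperature excluding retro-Michael erosion of the ethyl-bearing centre.

Step 5
Reactants: 7 tert-butyl (6S)-1-(4-azidobutyl)-6-ethyl-2,4-dioxocyclohexane-1-carboxylate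
Product: 9 (4R,5S)-4-(4-azidobutyl)-5-ethylcyclohexane-1,3-dione, via acid 8 (not isolated)
Conditions: CF3CO2H–CH2Cl2 (1:3), rt; evaporate; toluene, 70 °C
Reagents that add atoms: none
Why: Acidolysis of the tert-butyl ester gives a β-keto acid that decarboxylates on gentle warming, and acid-catalysed enolisation then lets C-4 settle trans (diequatorial) to the C-5 ethyl group under thermodynamic control, all under conditions that an alkyl azide tolerates.

Step 6
Reactants: 10 dimethyl N-(tert-butoxycarbonyl)-L-glutamate
Product: 11 dimethyl (2S,4S)-2-[(tert-butoxycarbonyl)amino]-4-methylpentanedioate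
Conditions: LiN(SiMe3)2 (2.1 equiv), THF, −78 °C; MeI, −78 °C; then AcOH
Reagents that add atoms: iodomethane, CI
Why: Alkylation of the chelated dilithio species (N-lithiocarbamate plus γ-ester enolate) with MeI proceeds with 1,3-asymmetric induction from C-2, the electrophile entering anti to the carbamate-bearing centre to set C-4 as S (dianion enolate alkylation).

Step 7
Reactants: 11 dimethyl (2S,4S)-2-[(tert-butoxycarbonyl)amino]-4-methylpentanedioate
Product: 13 (2S,4S)-4-methyl-5-oxooxolane-2-carboxylic acid (cis), via amino acid hydrochloride 12 (not isolated)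
Conditions: 6 M HCl, reflux; evaporate; NaNO2, 1 M HCl, 0 °C → rt
Reagents that add atoms: water, O
Why: Acid hydrolysis removes the Boc group and both methyl esters without touching either stereocentre, and nitrous acid deamination of the amino acid then passes through an α-lactone so that the γ-carboxyl closes the lactone with net retention at C-2 (diazotisation with double inversion), giving the cis acid.

Step 8
Reactants: 13 (2S,4S)-4-methyl-5-oxooxolane-2-carboxylic acid
Product: 16 (3S,5S)-5-(bromoacetyl)-3-methyloxolan-2-one, via mixed anhydride 14 (not isolated), via diazoketone 15 (not isolated)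
Conditions: i-BuOCOCl, N-methylmorpholine, THF, −15 °C; CH2N2, Et2O, 0 °C; 48% aq HBr, 0 °C
Reagents that add atoms: diazomethane, C=[N+]=[N-]; hydrogen bromide, Br
Why: Mixed-anhydride activation, acylation of diazomethane and hydrobromination of the diazoketone (Arndt–Eistert-type activation followed by Nierenstein-type HBr capture) convert the acid into the bromomethyl ketone without any base strong enough to enolise the oxygen-bearing stereocentre.

Step 9
Reactants: 9 (4R,5S)-4-(4-azidobutyl)-5-ethylcyclohexane-1,3-dione; 16 (3S,5S)-5-(bromoacetyl)-3-methyloxolan-2-one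
Product: 21 (6S,7R)-1,7-(butane-1,4-diyl)-6-ethyl-2-[(2S,4S)-4-methyl-5-oxooxolan-2-yl]-1,5,6,7-tetrahydro-4H-indol-4-one, via azido triketone 17 (not isolated), via iminophosphorane 18 (not isolated), via amino triketone 19 (not isolated), via bicyclic enaminone 20 (not isolated)
Conditions: 9 (1.05 equiv), KHCO3 (1.1 equiv), THF–H2O (4:1), 0 °C → rt; PPh3 (1.2 equiv), rt → 45 °C; AcOH, 70 °C
Reagents that add atoms: none
Why: The bicarbonate-generated enolate of 9 displaces bromide from 16 at the dione C-2 (SN2 C-alkylation, forming the C-3–C-3a bond) to give triketone 17, whose azide is reduced by PPh3 through iminophosphorane 18 and its hydrolysis (Staudinger reduction) to amine 19. In warm acetic acid 19 condenses with the ring carbonyl next to the tether to give vinylogous amide 20 (N-1–C-7a bond), and the enaminone nitrogen then condenses with the side-chain ketone in a Paal–Knorr cyclodehydration (N-1–C-2 bond) that aromatises ring A. Ring C closes by 7-exo-trig addition of the amine to the ring carbonyl followed by dehydration, and ring A by 5-exo-trig addition of the enaminone nitrogen to the side-chain carbonyl followed by dehydration. The closest known reaction type is the Hantzsch-type synthesis of 4-oxo-4,5,6,7-tetrahydroindoles from cyclohexane-1,3-diones, α-haloketones and primary amines, the amine here being delivered from within the dione. No stereocentre is created, and the existing ones are kept because bicarbonate is too weak to enolise the α-acyloxy ketone and C-7 loses its acidifying carbonyl once ring C has formed. The selectivity needed is between the two dione carbonyls, and the four-carbon tether secures it, since the adjacent carbonyl is reached through a seven-membered ring whereas the remote one would require a bridged nine-membered ring.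

Step 10
Reactants: 21 (6S,7R)-1,7-(butane-1,4-diyl)-6-ethyl-2-[(2S,4S)-4-methyl-5-oxooxolan-2-yl]-1,5,6,7-tetrahydro-4H-indol-4-one
Product: 22 (5S,6R,7R)-1,7-(butane-1,4-diyl)-6-ethyl-5-hydroxy-2-[(2S,4S)-4-methyl-5-oxooxolan-2-yl]-1,5,6,7-tetrahydro-4H-indol-4-one
Conditions: KN(SiMe3)2 (1.1 equiv), THF, −78 °C; 2-(phenylsulfonyl)-3-phenyloxaziridine (1.3 equiv), −78 °C; then AcOH
Reagents that add atoms: 2-(phenylsulfonyl)-3-phenyloxaziridine, O=S(=O)(c1ccccc1)N1OC1c1ccccc1
Why: Davis-type enolate hydroxylation: KN(SiMe3)2 deprotonates the only α-CH2 of the pyrrolyl ketone (kinetically preferred over the hindered lactone α-CH) and the oxaziridine transfers oxygen to the enolate face anti to the adjacent C-6 ethyl group, setting the C-5 hydroxyl trans to it.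

Step 11
Reactants: 22 (5S,6R,7R)-1,7-(butane-1,4-diyl)-6-ethyl-5-hydroxy-2-[(2S,4S)-4-methyl-5-oxooxolan-2-yl]-1,5,6,7-tetrahydro-4H-indol-4-one; 23 2-(diethoxyphosphoryl)propanoic acid
Product: 24 2-(diethoxyphosphoryl)propanoate ester of 22 at O-5
Conditions: DCC (1.3 equiv), DMAP (10 mol %), CH2Cl2, 0 °C → rt
Reagents that add atoms: none
Why: Steglich esterification (carbodiimide activation with DMAP acyl transfer) acylates the secondary α-ketol under near-neutral conditions that leave both the lactone and the ketol stereocentre untouched, the new phosphonate-bearing carbon being an irrelevant epimer mixture.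

Step 12
Reactants: 24 2-(diethoxyphosphoryl)propanoate ester of 22 at O-5
Product: 25 butenolide with ring D closed between O-5 and C-4 and a C-4=C(CH3) double bond
Conditions: NaH (1.05 equiv), THF, 0 °C → rt
Reagents that add atoms: none
Why: Intramolecular Horner–Wadsworth–Emmons olefination: the phosphonate carbanion adds to the adjacent C-4 ketone through a five-membered ring and syn-elimination of diethyl phosphate gives the tetrasubstituted butenolide, the single equivalent of NaH being consumed so that no base remains to epimerise C-5.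

Step 13
Reactants: 25 butenolide with ring D closed between O-5 and C-4 and a C-4=C(CH3) double bond
Product: 26 target CNP0232452.6
Conditions: H2 (10 bar), 5% Rh/Al2O3, EtOAc, rt
Reagents that add atoms: none
Why: Catalytic syn hydrogenation delivers both hydrogens to the convex face of the butenolide (the face of the C-5 hydrogen, anti to ring carbon C-6), which sets C-4 and the methyl-bearing carbon together as the all-cis lactone, and the neutral medium prevents epimerisation of the new α-centre while Rh keeps hydrogenolysis of the lactone C–O bonds low.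

Compound list
1 | tert-butyl ethyl malonate | CCOC(=O)CC(=O)OC(C)(C)C | starting material
2 | (E)-hex-3-en-2-one | CC/C=C/C(C)=O | starting material
3 | 1-tert-butyl 3-ethyl 2-[(3S)-5-oxohexan-3-yl]propanedioate (epimer mixture at the malonate carbon) | CC[C@H](C(C(=O)OCC)C(=O)OC(C)(C)C)CC(C)=O | intermediate
4 | 1-chloro-4-iodobutane | ClCCCCI | starting material
5 | 1-tert-butyl 3-ethyl 2-(4-chlorobutyl)-2-[(3S)-5-oxohexan-3-yl]propanedioate | CC[C@H](C(CCCCCl)(C(=O)OCC)C(=O)OC(C)(C)C)CC(C)=O | intermediate
6 | 1-tert-butyl 3-ethyl 2-(4-azidobutyl)-2-[(3S)-5-oxohexan-3-yl]propanedioate | CC[C@H](C(CCCCN=[N+]=[N-])(C(=O)OCC)C(=O)OC(C)(C)C)CC(C)=O | intermediate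
7 | tert-butyl (6S)-1-(4-azidobutyl)-6-ethyl-2,4-dioxocyclohexane-1-carboxylate | CC[C@H]1CC(=O)CC(=O)C1(CCCCN=[N+]=[N-])C(=O)OC(C)(C)C | intermediate
8 | (6S)-1-(4-azidobutyl)-6-ethyl-2,4-dioxocyclohexane-1-carboxylic acid (not isolated) | CC[C@H]1CC(=O)CC(=O)C1(CCCCN=[N+]=[N-])C(=O)O | intermediate
9 | (4R,5S)-4-(4-azidobutyl)-5-ethylcyclohexane-1,3-dione (trans) | CC[C@H]1CC(=O)CC(=O)[C@@H]1CCCCN=[N+]=[N-] | intermediate
10 | dimethyl N-(tert-butoxycarbonyl)-L-glutamate | COC(=O)CC[C@H](NC(=O)OC(C)(C)C)C(=O)OC | starting material
11 | dimethyl (2S,4S)-2-[(tert-butoxycarbonyl)amino]-4-methylpentanedioate | COC(=O)[C@@H](C)C[C@H](NC(=O)OC(C)(C)C)C(=O)OC | intermediate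
12 | (2S,4S)-4-methylglutamic acid hydrochloride (not isolated) | C[C@@H](C[C@H]([NH3+])C(=O)O)C(=O)O.[Cl-] | intermediate
13 | (2S,4S)-4-methyl-5-oxooxolane-2-carboxylic acid (cis) | O=C(O)[C@@H]1C[C@H](C)C(=O)O1 | intermediate
14 | isobutyl carbonic mixed anhydride of 13 (not isolated) | CC(C)COC(=O)OC(=O)[C@@H]1C[C@H](C)C(=O)O1 | intermediate
15 | (3S,5S)-5-(diazoacetyl)-3-methyloxolan-2-one (not isolated) | [N-]=[N+]=CC(=O)[C@@H]1C[C@H](C)C(=O)O1 | intermediate
16 | (3S,5S)-5-(bromoacetyl)-3-methyloxolan-2-one | O=C(CBr)[C@@H]1C[C@H](C)C(=O)O1 | intermediate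
17 | (4R,5S)-4-(4-azidobutyl)-5-ethyl-2-{2-[(2S,4S)-4-methyl-5-oxooxolan-2-yl]-2-oxoethyl}cyclohexane-1,3-dione (not isolated) | CC[C@H]1CC(=O)C(CC(=O)[C@@H]2C[C@H](C)C(=O)O2)C(=O)[C@@H]1CCCCN=[N+]=[N-] | intermediate
18 | triphenyliminophosphorane of 17, N=PPh3 in place of N3 (not isolated) | CC[C@H]1CC(=O)C(CC(=O)[C@@H]2C[C@H](C)C(=O)O2)C(=O)[C@@H]1CCCCN=P(c1ccccc1)(c1ccccc1)c1ccccc1 | intermediate
19 | (4R,5S)-4-(4-aminobutyl)-5-ethyl-2-{2-[(2S,4S)-4-methyl-5-oxooxolan-2-yl]-2-oxoethyl}cyclohexane-1,3-dione (not isolated) | CC[C@H]1CC(=O)C(CC(=O)[C@@H]2C[C@H](C)C(=O)O2)C(=O)[C@@H]1CCCCN | intermediate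
20 | (5aR,6S)-6-ethyl-9-{2-[(2S,4S)-4-methyl-5-oxooxolan-2-yl]-2-oxoethyl}-1,2,3,4,5,5a,6,7-octahydro-8H-1-benzazepin-8-one (not isolated) | CC[C@H]1CC(=O)C(CC(=O)[C@@H]2C[C@H](C)C(=O)O2)=C2NCCCC[C@H]12 | intermediate
21 | (6S,7R)-1,7-(butane-1,4-diyl)-6-ethyl-2-[(2S,4S)-4-methyl-5-oxooxolan-2-yl]-1,5,6,7-tetrahydro-4H-indol-4-one (ring B ketone) | CC[C@H]1CC(=O)c2cc([C@@H]3C[C@H](C)C(=O)O3)n3c2[C@@H]1CCCC3 | intermediate
22 | (5S,6R,7R)-1,7-(butane-1,4-diyl)-6-ethyl-5-hydroxy-2-[(2S,4S)-4-methyl-5-oxooxolan-2-yl]-1,5,6,7-tetrahydro-4H-indol-4-one (5-OH trans to 6-ethyl) | CC[C@H]1[C@H](O)C(=O)c2cc([C@@H]3C[C@H](C)C(=O)O3)n3c2[C@@H]1CCCC3 | intermediate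
23 | 2-(diethoxyphosphoryl)propanoic acid (racemic) | CCOP(=O)(OCC)C(C)C(=O)O | starting material
24 | 2-(diethoxyphosphoryl)propanoate ester of 22 at O-5 (epimer mixture at the phosphonate carbon) | CC[C@H]1[C@H](OC(=O)C(C)P(=O)(OCC)OCC)C(=O)c2cc([C@@H]3C[C@H](C)C(=O)O3)n3c2[C@@H]1CCCC3 | intermediate
25 | butenolide: ring D closed from O-5 through C(=O) and C(CH3)= to C-4; core (5S,6R,7R); pendant lactone (2S,4S) | CC[C@H]1[C@@H]2OC(=O)C(C)=C2c2cc([C@@H]3C[C@H](C)C(=O)O3)n3c2[C@@H]1CCCC3 | intermediate
26 | CNP0232452.6: ring D lactone cis-fused at C-4/C-5, core (4R,5S,6R,7R), ring D α-carbon R with CH3 cis to C-3a, pendant (2S,4S)-4-methyl-5-oxooxolan-2-yl at C-2 | CC[C@H]1[C@@H]2OC(=O)[C@H](C)[C@@H]2c2cc([C@@H]3C[C@H](C)C(=O)O3)n3c2[C@@H]1CCCC3 | target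

Total step count: 13 (dione branch steps 1–5, lactone branch steps 6–8, union step 9, endgame steps 10–13).
Longest linear sequence: 10 steps (steps 1–5, 9, 10–13).

Steps most likely to fail

Step 9. The risks are O-alkylation or double alkylation of the dione enolate, acid-promoted furan closure of the triketone before the nitrogen engages, slow closure of the seven-membered vinylogous amide so that intermolecular condensation takes over, and enolisation beside the side-chain ketone. The fallback sets out from 9 and 16 and returns at 21, and changes the order of bond formation using known chemistry. Staudinger reduction of 9 (PPh3, THF–H2O) should give (4R,5S)-4-(4-aminobutyl)-5-ethylcyclohexane-1,3-dione F1. Warming F1 in toluene with catalytic AcOH and removal of water should close the bicyclic vinylogous amide (5aR,6S)-6-ethyl-1,2,3,4,5,5a,6,7-octahydro-8H-1-benzazepin-8-one F2. The enaminone α-carbon of F2 is then alkylated by 16 (NaHCO3, EtOH, rt) to give 20, and heating with AcOH completes the cyclodehydration to 21, as in the classical enaminone/α-haloketone route to 4-oxotetrahydroindoles.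

Step 13. The risks are slow hydrogen uptake at the tetrasubstituted, pyrrole-conjugated alkene, hydrogenolysis of the allylic or pyrrolylic lactone C–O bonds, over-reduction of the pyrrole, and erosion of facial selectivity. The fallback sets out from 25 and returns at 26, and replaces surface hydrogenation by a homogeneous conjugate reduction. [(Ph3P)CuH]6 in toluene containing tert-butanol at rt should add hydride to C-4 from the convex face, and the copper enolate should be protonated as it forms from the same less hindered face, giving the same all-cis lactone without touching the pyrrole or the C–O bonds. No new compound is made on the way (F0).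

Step 12. The risks are sluggish addition of the phosphonate anion to the electron-rich (vinylogous amide) C-4 ketone, with base-mediated epimerisation at C-5 or cleavage of the ester becoming competitive. The fallback sets out from 22 and returns at 25, and replaces the olefination by a carbonyl addition followed by dehydration. Acylation of 22 with 2-bromopropanoyl bromide and pyridine in CH2Cl2 should give the 5-O-(2-bromopropanoyl) ester F3. Activated Zn dust in refluxing THF should then effect an intramolecular Reformatsky addition to the C-4 ketone, giving the 4-hydroxy lactone F4. Catalytic TsOH in CH2Cl2 should dehydrate the pyrrole-stabilised tertiary carbinol of F4 to butenolide 25.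

Further compounds
F1 | step 9 | (4R,5S)-4-(4-aminobutyl)-5-ethylcyclohexane-1,3-dione | CC[C@H]1CC(=O)CC(=O)[C@@H]1CCCCN
F2 | step 9 | (5aR,6S)-6-ethyl-1,2,3,4,5,5a,6,7-octahydro-8H-1-benzazepin-8-one | CC[C@H]1CC(=O)C=C2NCCCC[C@H]12
F3 | step 12 | 5-O-(2-bromopropanoyl) ester of 22 (epimer mixture at the bromine-bearing carbon) | CC[C@H]1[C@H](OC(=O)C(C)Br)C(=O)c2cc([C@@H]3C[C@H](C)C(=O)O3)n3c2[C@@H]1CCCC3
F4 | step 12 | 4-hydroxy lactone: ring D closed with a tertiary hydroxyl on C-4 (mixture at C-4 and the methyl-bearing carbon) | CC[C@H]1[C@@H]2OC(=O)C(C)C2(O)c2cc([C@@H]3C[C@H](C)C(=O)O3)n3c2[C@@H]1CCCC3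
F0 | step 13 | none | none
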